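**Retrosynthetic overview**
1. Target 32 ⇐ acylation of O8 with acid 30 and desilylation of the bicyclic core 26/27.
2. Core 26 ⇐ nine-membered lactone 22 + Ph3P=C=C=O (23). ε-C-acylation forms C3–C4 and an intramolecular Wittig reaction forms C1=C2; this closes the furanone ring (O4, C1, C2, C3, C4) and with it the ten-membered carbocycle C1–C10.
3. Enabling feature: C4 is at once the carbinol carbon of the lactone ester C1(=O)–O4–C4 and the ε-carbon of the γ-ylidene butenolide C4–C5=C6–C7=C11–C12=O. Deprotonation therefore gives an aromatic 2-oxidofuran trienolate that is nucleophilic at C4, and the ester carbonyl C1 is placed to close a five-membered ring onto the new acyl group.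
4. 22 ⇐ furan-fused lactone 20 by singlet-oxygen oxidation of the 2-silylfuran and in-ring dehydration (the ring fixes the C5=C6 geometry) ⇐ seco acid 19 by macrolactonization (O4–C1).
5. 19 ⇐ furan-3-ylmethanol by three directed lithiations (silyl to C12, Weinreb amide 5 to C7, (S)-propylene oxide to C6) and CBS reduction (C8); C10 comes from (R)-3-bromo-2-methylpropan-1-ol. Ring order: furan (bought) → nine-membered lactone → butenolide → furanone and ten-membered carbocycle together.

Key step: step 15

Remark: locants C1–C15 are the germacrane locants of the target (C12 the lactone carbonyl, C13 its CH2O, C14 the methyl on C10, C15 the methyl on C4, O4 the oxygen joining C1 and C4) and are used for all intermediates; the C4 configuration of 17–22 is erased in step 15 and is chosen (S) only to keep these compounds single diastereomers, and 21 is expected as a mixture of C6 epimers (ring–chain tautomers) and is drawn without a C6 descriptor.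

**Step 1**
Reactants: 1 (R)-3-bromo-2-methylpropan-1-ol
Product: 2 (R)-(3-bromo-2-methylpropoxy)(tert-butyl)dimethylsilane
Conditions: TBSCl, imidazole, DMF, 0 → 23 °C
Reagents that add atoms: tert-butyldimethylsilyl chloride (TBSCl), CC(C)(C)[Si](C)(C)Cl
Why: Imidazole-promoted O-silylation of a primary alcohol, which leaves the future C10 stereocentre untouched.

**Step 2**
Reactants: 2 (R)-(3-bromo-2-methylpropoxy)(tert-butyl)dimethylsilane; 3 N-methoxy-N-methylcarbamoyl chloride
Product: 5 (S)-4-((tert-butyldimethylsilyl)oxy)-N-methoxy-N,3-dimethylbutanamide, via Grignard reagent 4 (not isolated)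
Conditions: Mg, I2 (cat.), THF, 40 °C; then added to 3 (1.5 equiv), THF, −78 → 0 °C
Reagents that add atoms: magnesium, [Mg] (kept only in intermediate 4)
Why: Grignard formation and acylation by a carbamoyl chloride (Weinreb amide synthesis), run by adding 4 to excess 3 at low temperature so that the less electrophilic product amide is not attacked.

**Step 3**
Reactants: 6 furan-3-ylmethanol
Product: 7 tert-butyl(furan-3-ylmethoxy)dimethylsilane
Conditions: TBSCl, imidazole, CH2Cl2, 23 °C
Reagents that add atoms: tert-butyldimethylsilyl chloride (TBSCl), CC(C)(C)[Si](C)(C)Cl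
Why: Standard O-silylation that sets up the silyl migration of step 4.

**Step 4**
Reactants: 7 tert-butyl(furan-3-ylmethoxy)dimethylsilane
Product: 9 (2-(tert-butyldimethylsilyl)furan-3-yl)methanol, via 2-lithiofuran 8 (not isolated)
Conditions: n-BuLi, HMPA, THF, −78 → 0 °C; H2O
Reagents that add atoms: n-butyllithium, [Li]CCCC (lithium kept only in intermediate 8)
Why: Ether-directed lithiation at the furan 2-position followed by 1,4 O-to-C silyl migration (retro-Brook type) is the established route to 2-silyl-3-furanmethanols; the silyl group marks C12 for step 13 and blocks this alpha position.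

**Step 5**
Reactants: 9 (2-(tert-butyldimethylsilyl)furan-3-yl)methanol; 5 (S)-4-((tert-butyldimethylsilyl)oxy)-N-methoxy-N,3-dimethylbutanamide
Product: 11 hydroxy ketone (10S): furan with C12 TBS, C11 CH2OH, C7 C(=O)CH2CH(CH3)CH2OTBS, C6 H, via dilithio species 10 (not isolated)
Conditions: n-BuLi (2.2 equiv), DME, 0 °C; then 5, −78 → 0 °C; H2O
Reagents that add atoms: n-butyllithium, [Li]CCCC (lithium kept only in intermediate 10)
Why: Alkoxide-directed ortho-lithiation of 2-silyl-3-furanmethanols takes place at the furan 4-position (the future C7), and single acylation of the aryllithium by the Weinreb amide through its chelated tetrahedral intermediate forms the C7–C8 bond.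

**Step 6**
Reactants: 11 hydroxy ketone
Product: 12 TBDPS ether of 11 (C11 CH2OTBDPS)
Conditions: TBDPSCl, imidazole, DMF, 23 °C
Reagents that add atoms: tert-butyldiphenylsilyl chloride (TBDPSCl), CC(C)(C)[Si](Cl)(c1ccccc1)c1ccccc1
Why: O-silylation of the primary alcohol, which also draws any cyclic hemiketal form of 11 to the open ketone.

**Step 7**
Reactants: 12 silyl ether ketone
Product: 13 (8S,10S)-alcohol: C7 CH(OH)CH2CH(CH3)CH2OTBS
Conditions: (R)-2-methyl-CBS-oxazaborolidine (0.2 equiv), BH3·SMe2, THF, −20 °C; MeOH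
Reagents that add atoms: none
Why: Corey–Bakshi–Shibata reduction of an aryl alkyl ketone; with the furyl group as the large substituent the (R)-catalyst should deliver hydride to give the (8S)-carbinol under reagent control, the remote C10 centre having no say.

**Step 8**
Reactants: 13 (8S,10S)-alcohol
Product: 14 (8S,10S)-C8 TBS ether
Conditions: TBSOTf, 2,6-lutidine, CH2Cl2, −78 → 0 °C
Reagents that add atoms: tert-butyldimethylsilyl triflate (TBSOTf), CC(C)(C)[Si](C)(C)OS(=O)(=O)C(F)(F)F
Why: Silyl triflate silylation of a hindered secondary alcohol.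

**Step 9**
Reactants: 14 (8S,10S)-C8 TBS ether; 15 (S)-2-methyloxirane
Product: 17 (4S,8S,10S)-furan alcohol: C6 CH2CH(OH)CH3, via 6-lithiofuran 16 (not isolated)
Conditions: n-BuLi, TMEDA, THF, −78 → 0 °C; then 15, BF3·OEt2, −78 °C; H2O
Reagents that add atoms: n-butyllithium, [Li]CCCC (lithium kept only in intermediate 16)
Why: The only ring hydrogen left is the alpha-hydrogen at C6, so the lithiation is regiodefined, and BF3-assisted SN2 opening of the epoxide at its CH2 terminus forms C5–C6 and carries the (S)-carbinol C4 in unchanged.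

**Step 10**
Reactants: 17 (4S,8S,10S)-furan alcohol
Product: 18 (4S,8S,10S)-diol: C1 CH2OH free, C4 OH free
Conditions: HF·pyridine, pyridine, THF, 0 °C
Reagents that add atoms: none
Why: Selective desilylation; buffered HF should cleave the unhindered primary TBS ether far faster than the hindered secondary TBS ether, the primary TBDPS ether or the furyl C–Si bond.

**Step 11**
Reactants: 18 (4S,8S,10S)-diol
Product: 19 (4S,8S,10S)-hydroxy acid (seco acid): C1 CO2H
Conditions: TEMPO (0.2 equiv), PhI(OAc)2 (2.5 equiv), MeCN/H2O 1:1, 0 → 23 °C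
Reagents that add atoms: water, O
Why: Oxoammonium (TEMPO/PhI(OAc)2) oxidation is selective for the primary alcohol and in water carries the aldehyde hydrate on to the acid, leaving the secondary C4 hydroxyl for the lactonization.

**Step 12**
Reactants: 19 (4S,8S,10S)-hydroxy acid
Product: 20 (4S,8S,10S) furan-fused nine-membered lactone (ring atoms C1, O4, C4, C5, C6, C7, C8, C9, C10)
Conditions: MNBA (2-methyl-6-nitrobenzoic anhydride), DMAP, Et3N, CH2Cl2, 23 °C, slow addition, 1 mM
Reagents that add atoms: none
Why: Shiina macrolactonization (acyl activation, retention at C4) at high dilution; both chains sit on the adjacent carbons C6 and C7 of the planar furan, which holds the two termini close and should favour closure of the nine-membered ring.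

**Step 13**
Reactants: 20 furan-fused nine-membered lactone
Product: 21 (4S,8S,10S) gamma-hydroxybutenolide lactone (C12=O, C6–OH, C7=C11)
Conditions: O2, tetraphenylporphyrin (cat.), visible light, CH2Cl2, −78 °C; then H2O
Reagents that add atoms: oxygen, O=O
Why: Silyl-directed furan photooxygenation: [4+2] addition of singlet oxygen across C6 and C12, then C-to-O silyl shift with O–O cleavage, gives the silyl ester of the (Z)-4-oxo-enoic acid, which on aqueous work-up closes to the gamma-hydroxybutenolide with the carbonyl at the silyl-bearing carbon C12.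

**Step 14**
Reactants: 21 gamma-hydroxybutenolide lactone
Product: 22 (4S,8S,10S) gamma-ylidene butenolide lactone (C5=C6 with C4 cis to C7)
Conditions: MsCl, Et3N, DMAP (cat.), CH2Cl2, −20 → 23 °C
Reagents that add atoms: none
Why: Dehydration of a gamma-hydroxybutenolide (pseudo-acid) to the gamma-ylidene butenolide by mesylation and loss of H5; only C5 carries hydrogen, and the nine-membered ring admits only the cis in-ring C5=C6 bond, which is the geometry of the target.

**Step 15**
Reactants: 22 gamma-ylidene butenolide lactone; 23 (triphenylphosphoranylidene)ketene (Ph3P=C=C=O)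
Product: 26 (4S,8S,10S) protected furanone core (8-O-TBS, 13-O-TBDPS), via trienolate 24 (not isolated), via keto ylide 25 (not isolated)
Conditions: 23 (1.5 equiv), DBU (0.3 equiv), PhMe, 60 °C, then 110 °C
Reagents that add atoms: none
Why: Proposed new method: DBU reversibly removes H4, which is alpha to the lactone oxygen O4 and at the same time the epsilon-hydrogen of the ylidene butenolide (C4–C5=C6–C7=C11–C12=O), to give the aromatic 2-oxidofuran trienolate 24; its remote carbon C4 adds to the central carbon of the cumulated ylide 23 (C3–C4 bond), proton return from DBU-H+ gives the keto ylide 25, and on heating the ylide carbon C2 of 25 attacks the lactone carbonyl C1 and Ph3PO is lost to leave C1=C2. The closest known reaction types are the addition of alcohols, amines and enolised 1,3-dicarbonyl compounds across Ph3P=C=C=O with subsequent intramolecular Wittig olefination (tetronates from alpha-hydroxy esters), the thermal intramolecular Wittig reaction of alpha-acyloxy keto ylides at the ester carbonyl that gives 3(2H)-furanones, and epsilon-selective (bis-vinylogous) reactions of furan-based trienolates. The C3–C4 bond forms between two molecules and closes no ring; the Wittig step closes the furanone ring (O4, C1, C2, C3, C4) by 5-exo-trig attack on C1=O and, because the new C2–C3 bridge spans C1 and C4 of the nine-membered lactone, the same bond completes the ten-membered carbocycle C1–C10 with no separate medium-ring C–C closure. The quaternary stereocentre C4 is set in the acylation: in 24 the cis C4=C5 enol ester is held in the nine-membered ring, whose C1–C10–C9 bridge, oriented by the C8 silyloxy and C10 methyl groups, lies over one face of C4, so 23 is expected to add to the open face and give (4S), while C8 and C10 are not touched. The step needs attack at C4 in preference to the oxygen on C12, C11 and C6, which should be secured because only C4 attack keeps the conjugated ylidene butenolide, because the O-acyl product is an activated ester that can return to 24, and because only the C4 adduct can close a five-membered ring; it also needs acylation to outrun 1,2-acyl shift of the acyloxy carbanion, which delocalisation of the charge into the oxidofuran should secure.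

**Step 16**
Reactants: 26 protected furanone core
Product: 27 (4S,8S,10S) 8-hydroxy-13-O-TBDPS core
Conditions: HF·pyridine, pyridine, THF, 0 → 23 °C
Reagents that add atoms: none
Why: Selective desilylation; buffered HF should cleave the secondary TBS ether while the far more acid-stable primary TBDPS ether is kept.

**Step 17**
Reactants: 28 ethyl 2-(hydroxymethyl)acrylate
Product: 29 ethyl 2-(((tert-butyldimethylsilyl)oxy)methyl)acrylate
Conditions: TBSCl, imidazole, CH2Cl2, 0 → 23 °C
Reagents that add atoms: tert-butyldimethylsilyl chloride (TBSCl), CC(C)(C)[Si](C)(C)Cl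
Why: O-silylation of the primary allylic alcohol.

**Step 18**
Reactants: 29 ethyl 2-(((tert-butyldimethylsilyl)oxy)methyl)acrylate
Product: 30 2-(((tert-butyldimethylsilyl)oxy)methyl)acrylic acid
Conditions: LiOH, THF/H2O, 0 °C; then 1 M HCl to pH 4
Reagents that add atoms: lithium hydroxide, [Li+].[OH-]
Why: Saponification of the ethyl ester at 0 °C, the silyl ether keeping the hydroxyl from adding to the acrylate.

**Step 19**
Reactants: 27 8-hydroxy-13-O-TBDPS core; 30 2-(((tert-butyldimethylsilyl)oxy)methyl)acrylic acid
Product: 31 fully protected target (8-O-[2-(TBSOCH2)acryloyl], 13-O-TBDPS)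
Conditions: 30, 2,4,6-trichlorobenzoyl chloride, Et3N, THF, 23 °C; then 27, DMAP, PhMe, 23 °C
Reagents that add atoms: none
Why: Yamaguchi esterification (mixed anhydride, DMAP acyl transfer) acylates the hindered secondary C8 hydroxyl with retention of configuration.

**Step 20**
Reactants: 31 fully protected target
Product: 32 target, (4S,8S,10S)
Conditions: HF·pyridine (excess), pyridine, THF, 0 → 23 °C
Reagents that add atoms: none
Why: Global fluoride desilylation of both primary silyl ethers under mildly acidic conditions that should spare the acrylate, the enol lactone and the furanone.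

**Compound list**
1 | (R)-3-bromo-2-methylpropan-1-ol | BrC[C@H](C)CO | starting material
2 | (R)-(3-bromo-2-methylpropoxy)(tert-butyl)dimethylsilane | BrC[C@H](C)CO[Si](C)(C)C(C)(C)C | intermediate
3 | N-methoxy-N-methylcarbamoyl chloride | CON(C)C(Cl)=O | starting material
4 | (3-((tert-butyldimethylsilyl)oxy)-2-methylpropyl)magnesium bromide, configuration as in 2 | Br[Mg]C[C@H](C)CO[Si](C)(C)C(C)(C)C | intermediate (not isolated)
5 | (S)-4-((tert-butyldimethylsilyl)oxy)-N-methoxy-N,3-dimethylbutanamide | CON(C)C(=O)C[C@H](C)CO[Si](C)(C)C(C)(C)C | intermediate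
6 | furan-3-ylmethanol | OCc1ccoc1 | starting material
7 | tert-butyl(furan-3-ylmethoxy)dimethylsilane | CC(C)(C)[Si](C)(C)OCc1ccoc1 | intermediate
8 | 2-lithio derivative of 7 | [Li]c1occc1CO[Si](C)(C)C(C)(C)C | intermediate (not isolated)
9 | (2-(tert-butyldimethylsilyl)furan-3-yl)methanol | OCc1ccoc1[Si](C)(C)C(C)(C)C | intermediate
10 | O,C4-dilithio derivative of 9 | [Li]OCc1c([Li])coc1[Si](C)(C)C(C)(C)C | intermediate (not isolated)
11 | (S)-4-((tert-butyldimethylsilyl)oxy)-1-(5-(tert-butyldimethylsilyl)-4-(hydroxymethyl)furan-3-yl)-3-methylbutan-1-one | OCc1c(C(=O)C[C@H](C)CO[Si](C)(C)C(C)(C)C)coc1[Si](C)(C)C(C)(C)C | intermediate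
12 | TBDPS ether of 11 (C13 OTBDPS) | O=C(C[C@H](C)CO[Si](C)(C)C(C)(C)C)c1coc([Si](C)(C)C(C)(C)C)c1CO[Si](c2ccccc2)(c2ccccc2)C(C)(C)C | intermediate
13 | (8S,10S)-alcohol from 12 | O[C@H](c1coc([Si](C)(C)C(C)(C)C)c1CO[Si](c2ccccc2)(c2ccccc2)C(C)(C)C)C[C@H](C)CO[Si](C)(C)C(C)(C)C | intermediate
14 | (8S,10S)-C8 TBS ether of 13 | CC(C)(C)[Si](C)(C)O[C@H](c1coc([Si](C)(C)C(C)(C)C)c1CO[Si](c2ccccc2)(c2ccccc2)C(C)(C)C)C[C@H](C)CO[Si](C)(C)C(C)(C)C | intermediate
15 | (S)-2-methyloxirane | C[C@H]1CO1 | starting material
16 | C6-lithio derivative of 14 | CC(C)(C)[Si](C)(C)O[C@H](c1c([Li])oc([Si](C)(C)C(C)(C)C)c1CO[Si](c2ccccc2)(c2ccccc2)C(C)(C)C)C[C@H](C)CO[Si](C)(C)C(C)(C)C | intermediate (not isolated)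
17 | (4S,8S,10S)-furan alcohol (C6 CH2CH(OH)CH3) | CC(C)(C)[Si](C)(C)O[C@H](c1c(C[C@H](C)O)oc([Si](C)(C)C(C)(C)C)c1CO[Si](c2ccccc2)(c2ccccc2)C(C)(C)C)C[C@H](C)CO[Si](C)(C)C(C)(C)C | intermediate
18 | (4S,8S,10S)-diol (C1 CH2OH, C4 OH) | CC(C)(C)[Si](C)(C)O[C@H](c1c(C[C@H](C)O)oc([Si](C)(C)C(C)(C)C)c1CO[Si](c2ccccc2)(c2ccccc2)C(C)(C)C)C[C@H](C)CO | intermediate
19 | (4S,8S,10S)-hydroxy acid (seco acid) | CC(C)(C)[Si](C)(C)O[C@H](c1c(C[C@H](C)O)oc([Si](C)(C)C(C)(C)C)c1CO[Si](c2ccccc2)(c2ccccc2)C(C)(C)C)C[C@H](C)C(=O)O | intermediate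
20 | (4S,8S,10S) furan-fused nine-membered lactone | CC(C)(C)[Si](C)(C)O[C@H]1C[C@H](C)C(=O)O[C@@H](C)Cc2oc([Si](C)(C)C(C)(C)C)c(CO[Si](c3ccccc3)(c3ccccc3)C(C)(C)C)c21 | intermediate
21 | (4S,8S,10S) gamma-hydroxybutenolide lactone, C6 epimers | CC(C)(C)[Si](C)(C)O[C@H]1C[C@H](C)C(=O)O[C@@H](C)CC2(O)OC(=O)C(CO[Si](c3ccccc3)(c3ccccc3)C(C)(C)C)=C21 | intermediate
22 | (4S,8S,10S) gamma-ylidene butenolide lactone (C4 cis to C7 across C5=C6) | CC(C)(C)[Si](C)(C)O[C@H]1C[C@H](C)C(=O)O[C@@H](C)/C=C2/OC(=O)C(CO[Si](c3ccccc3)(c3ccccc3)C(C)(C)C)=C21 | intermediate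
23 | (triphenylphosphoranylidene)ketene | O=C=C=P(c1ccccc1)(c1ccccc1)c1ccccc1 | starting material
24 | 2-oxidofuran trienolate of 22 (DBU-H+ counter-ion) | CC(C)(C)[Si](C)(C)O[C@H]1C[C@H](C)C(=O)O/C(C)=C\c2oc([O-])c(CO[Si](c3ccccc3)(c3ccccc3)C(C)(C)C)c21 | intermediate (not isolated)
25 | (4S)-keto ylide (C4 bears C(=O)CH=PPh3) | CC(C)(C)[Si](C)(C)O[C@H]1C[C@H](C)C(=O)O[C@](C)(C(=O)C=P(c3ccccc3)(c3ccccc3)c3ccccc3)/C=C2/OC(=O)C(CO[Si](c4ccccc4)(c4ccccc4)C(C)(C)C)=C21 | intermediate (not isolated)
26 | (4S,8S,10S) protected furanone core (8-O-TBS, 13-O-TBDPS) | CC(C)(C)[Si](C)(C)O[C@H]1C[C@H](C)C2=CC(=O)[C@](C)(/C=C3/OC(=O)C(CO[Si](c4ccccc4)(c4ccccc4)C(C)(C)C)=C31)O2 | intermediate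
27 | (4S,8S,10S) 8-hydroxy-13-O-TBDPS core | O[C@H]1C[C@H](C)C2=CC(=O)[C@](C)(/C=C3/OC(=O)C(CO[Si](c4ccccc4)(c4ccccc4)C(C)(C)C)=C31)O2 | intermediate
28 | ethyl 2-(hydroxymethyl)acrylate | C=C(CO)C(=O)OCC | starting material
29 | ethyl 2-(((tert-butyldimethylsilyl)oxy)methyl)acrylate | C=C(CO[Si](C)(C)C(C)(C)C)C(=O)OCC | intermediate
30 | 2-(((tert-butyldimethylsilyl)oxy)methyl)acrylic acid | C=C(CO[Si](C)(C)C(C)(C)C)C(=O)O | intermediate
31 | fully protected target (side-chain O-TBS, 13-O-TBDPS) | C=C(CO[Si](C)(C)C(C)(C)C)C(=O)O[C@H]1C[C@H](C)C2=CC(=O)[C@](C)(/C=C3/OC(=O)C(CO[Si](c4ccccc4)(c4ccccc4)C(C)(C)C)=C31)O2 | intermediate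
32 | target, (4S,8S,10S) | C=C(CO)C(=O)O[C@H]1C[C@H](C)C2=CC(=O)[C@](C)(/C=C3/OC(=O)C(CO)=C31)O2 | target

**Step count and risks**
Total step count: 20. Longest linear sequence: 16 steps (steps 1, 2, 5–16, 19, 20; the branch from 6 through steps 3 and 4 is equally long).

Steps most likely to fail:

1. Step 15 (Proposed new method). The trienolate may be acylated at the oxygen on C12, at C11 or at C6 instead of at C4; the ylide may add to the other face of C4 (the facial preference rests on a conformational argument that has not been modelled); the acyloxy carbanion may undergo 1,2-acyl shift with ring contraction; or the base may epimerize C10 in the product. The fallback uses known reaction types only and sets out from 22. Soft enolization (TBSOTf, Et3N, CH2Cl2) should give the silyl trienol ether F1. A remote, epsilon-selective (bis-vinylogous) Mukaiyama aldol reaction of this furan-based silyl trienol ether with acetaldehyde under SiCl4 and a chiral bisphosphoramide Lewis base, whose enantiomer is chosen for the required face of C4, should give the C4-quaternary aldol adduct F2. Dess–Martin oxidation gives the methyl ketone F3. LiHMDS (THF, −78 °C) forms the methyl ketone enolate, which attacks the lactone carbonyl C1 across the ring to give the cyclic hemiketal F4; this is dehydrated without purification (p-TsOH, PhMe) by the classical route from alpha-acyloxy ketones to 3(2H)-furanones. The fallback returns to the route at 26.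

2. Step 12. Intermolecular acylation (cyclic dimer and oligomers) may outrun closure of the strained nine-membered ring. The fallback closes the ring at the other ester bond, O4–C4. Starting from 19, Mitsunobu macrolactonization (PPh3, DIAD, PhMe, high dilution) activates the C4 carbinol and displaces it with inversion to give the (4R)-lactone F5. Because C4 is made planar in step 15, the inversion is without consequence. F5 is carried through the conditions of step 13 to the (4R)-hydroxybutenolide F6 and of step 14 to the (4R)-ylidene butenolide lactone F7. Under the conditions of step 15, F7 gives the same trienolate, so the fallback returns to the route at 24 and hence 26.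

3. Step 16. The primary TBDPS ether may be lost together with the hindered secondary TBS ether, or the TBS ether may cleave too slowly for the sensitive core to survive. The fallback relays the protecting groups and sets out from 26. Excess HF·pyridine removes both silyl ethers to give the diol F8. Silylation at −20 °C (TBSCl, imidazole) should take only the unhindered primary C13 hydroxyl and give the mono-TBS ether F9. Esterification with 30 as in step 19 gives the bis-TBS ester F10, and desilylation as in step 20 returns to the route at 32.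

**Further compounds**
F1 | step 15 | silyl trienol ether of 22 (2-TBSO-furan, C4=C5 enol ester) | CC(C)(C)[Si](C)(C)O[C@H]1C[C@H](C)C(=O)O/C(C)=C\c2oc(O[Si](C)(C)C(C)(C)C)c(CO[Si](c3ccccc3)(c3ccccc3)C(C)(C)C)c21
F2 | step 15 | (4S)-aldol adduct, C4 bears CH(OH)CH3, carbinol epimers | CC(C)(C)[Si](C)(C)O[C@H]1C[C@H](C)C(=O)O[C@](C)(C(C)O)/C=C2/OC(=O)C(CO[Si](c3ccccc3)(c3ccccc3)C(C)(C)C)=C21
F3 | step 15 | (4S)-methyl ketone, C4 bears C(=O)CH3 | CC(C)(C)[Si](C)(C)O[C@H]1C[C@H](C)C(=O)O[C@](C)(C(C)=O)/C=C2/OC(=O)C(CO[Si](c3ccccc3)(c3ccccc3)C(C)(C)C)=C21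
F4 | step 15 | cyclic hemiketal (C1 OH, C2 H2, C3 ketone), C1 epimers | CC(C)(C)[Si](C)(C)O[C@H]1C[C@H](C)C2(O)CC(=O)[C@](C)(/C=C3/OC(=O)C(CO[Si](c4ccccc4)(c4ccccc4)C(C)(C)C)=C31)O2
F5 | step 12 | (4R,8S,10S) furan-fused nine-membered lactone | CC(C)(C)[Si](C)(C)O[C@H]1C[C@H](C)C(=O)O[C@H](C)Cc2oc([Si](C)(C)C(C)(C)C)c(CO[Si](c3ccccc3)(c3ccccc3)C(C)(C)C)c21
F6 | step 12 | (4R,8S,10S) gamma-hydroxybutenolide lactone, C6 epimers | CC(C)(C)[Si](C)(C)O[C@H]1C[C@H](C)C(=O)O[C@H](C)CC2(O)OC(=O)C(CO[Si](c3ccccc3)(c3ccccc3)C(C)(C)C)=C21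
F7 | step 12 | (4R,8S,10S) gamma-ylidene butenolide lactone | CC(C)(C)[Si](C)(C)O[C@H]1C[C@H](C)C(=O)O[C@H](C)/C=C2/OC(=O)C(CO[Si](c3ccccc3)(c3ccccc3)C(C)(C)C)=C21
F8 | step 16 | (4S,8S,10S) 8,13-diol core | O[C@H]1C[C@H](C)C2=CC(=O)[C@](C)(/C=C3/OC(=O)C(CO)=C31)O2
F9 | step 16 | (4S,8S,10S) 8-hydroxy-13-O-TBS core | O[C@H]1C[C@H](C)C2=CC(=O)[C@](C)(/C=C3/OC(=O)C(CO[Si](C)(C)C(C)(C)C)=C31)O2
F10 | step 16 | bis-TBS protected target | C=C(CO[Si](C)(C)C(C)(C)C)C(=O)O[C@H]1C[C@H](C)C2=CC(=O)[C@](C)(/C=C3/OC(=O)C(CO[Si](C)(C)C(C)(C)C)=C31)O2
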